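## Strategy

- **Cuts.** The dihydropyran ring is opened in a retro-[4+2] sense at C3–C4 and O1–C2 (C2 is the spiro carbon, pinane C2'), after an oxygen is put back on the pinane methylene C3'. The heterodiene is then cut at its exocyclic C4=C4a bond into an aldehyde and a cyclic trione, and the trione at its four C–CH3 bonds and its C–acetyl bond back to an acylphloroglucinol.
- **Enabling feature.** Ring O1–C2–C3–C4–C4a=C8a shares its enol ether bond C4a=C8a with the tetramethylcyclohexanetrione ring and is spiro-linked at C2 to the pinane. It is therefore the formal adduct of a 1-oxadiene (O1=C8a–C4a=C4) with the exocyclic alkene C2'=C10' of a pinene, and the flanking C3' methylene can travel as a carbinol that is deoxygenated afterwards.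
- **Forward order.** The trione ring is freed from the arene by dearomative tetramethylation and deacetylation. The pinane bicycle is bought whole and hydroxylated at C3'. The dihydropyran ring is closed last in a one-pot Knoevenagel/oxa-Diels–Alder reaction, and the auxiliary oxygen is removed through a xanthate.
- **Stereochemistry.** C1' and C5' come from (−)-β-pinene. The C3' carbinol is placed by SeO2 on the face away from the gem-dimethyl bridge. Spiro C2 arises by cycloaddition on that same face. C4 follows from the diene orientation (isobutyl outside, trione under C1') that the C3' hydroxyl is meant to enforce.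

Key step: step 4

Remarks on the chemistry:
- Locants: chromene core O1, C2 (spiro), C3, C4, C4a, C5 to C8, C8a; pinane atoms are primed (C1' to C7', with C2' = C2, and the exocyclic carbon C10' of the pinenes becoming C3).
- Assumption: (−)-β-pinene of high enantiomeric purity is used, since it is the only source of absolute configuration.
- The descriptors at C1' and C5' change along the route (S,S in 5; R,R in 6, 9 and 10; R,S in 11) only because the CIP priorities change. No bond at these centres is touched.

## Route

Step 1
Reactants: 1 phloroacetophenone (2,4,6-trihydroxyacetophenone); 2 iodomethane
Product: 3 acetylsyncarpic acid (2-acetyl-3-hydroxy-4,4,6,6-tetramethylcyclohex-2-ene-1,5-dione)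
Conditions: MeI (excess), NaOMe (excess), MeOH, 0 °C to reflux; then aq. HCl
Reagents that add atoms: iodomethane 2 (CI)
Why: Base-mediated dearomative C-alkylation of an acylphloroglucinol, in which each C-methylation at the two free ring carbons leaves a β-dicarbonyl that is deprotonated and methylated again until both carbons are quaternary, which ends the sequence at the achiral, acidic β-triketone 3.

Step 2
Reactants: 3 acetylsyncarpic acid
Product: 4 syncarpic acid (3-hydroxy-4,4,6,6-tetramethylcyclohex-2-ene-1,5-dione)
Conditions: 6 M aq. HCl, reflux
Reagents that add atoms: none
Why: Acid-catalysed retro-Claisen cleavage of the exocyclic acyl group of a β-triketone through its hydrate, which releases acetic acid and leaves the cyclic trione as its stable enol 4 with no stereocentre involved.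

Step 3
Reactants: 5 (1S,5S)-(−)-β-pinene
Product: 6 (1R,3S,5R)-trans-pinocarveol (hydroxyl on C3' trans to the gem-dimethyl bridge)
Conditions: SeO2 (cat.), t-BuOOH, CH2Cl2, rt
Reagents that add atoms: tert-butyl hydroperoxide (CC(C)(C)OO)
Why: Riley allylic oxidation in its catalytic Sharpless form, in which an ene reaction of the selenium reagent at the exocyclic C10' and a [2,3]-sigmatropic shift return the exocyclic alkene and place oxygen on C3', both on the face away from the gem-dimethyl bridge, so that the new carbinol is 3'S (trans) while C1' and C5' keep their spatial arrangement.

Step 4
Reactants: 4 syncarpic acid; 7 isovaleraldehyde (3-methylbutanal); 6 trans-pinocarveol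
Product: 9 3'-hydroxy spiro adduct (2R,4R,1'R,3'S,5'R; hydroxyl on C3' cis to O1), via alkylidene triketone heterodiene 8 (not isolated)
Conditions: ethylenediammonium diacetate (10 mol%), PhMe, 60–70 °C; 6 in excess, 4 added in portions
Reagents that add atoms: none
Why: Proposed new method: the amine salt condenses 4 with 7 (Knoevenagel) to the ring-locked s-cis 1-oxadiene 8, which the nucleophilic exocyclic alkene of 6 should trap in a concerted but asynchronous inverse-electron-demand oxa-[4+2] cycloaddition, C3–C4 bonding to the terminal CH2 running ahead of O1–C2 bonding, so that no free pinanyl cation arises and the cyclobutane stays closed. The closest known reaction type is the thermal hetero-Diels–Alder trapping of in situ 2-alkylidene 1,3-diones and syncarpic-acid-derived alkylidene triketones by β-pinene and other 1,1-disubstituted terpene alkenes; new here is the free allylic hydroxyl on the dienophile and the steering role asked of it. The dihydropyran ring is closed by this intermolecular [4π+2π] cycloaddition, with both new bonds formed suprafacially on one face of the alkene. Spiro C2 (R) is fixed by addition on the face away from the C6' bridge, whose inward methyl covers the other face, so O1 ends up cis to the C3' hydroxyl. C4 (R) is fixed by the orientation of the diene, isobutyl in the outside position and the triketone ring under the C1' flank of the alkene, because the C3' hydroxyl on the attacked face occupies the space that the C8a/C8 flank would need in the C3'-side approach leading to 4S and can instead hydrogen-bond to the arriving carbonyl oxygen. The step therefore needs face, regio and orientational selectivity and must beat the ene path: the bridge, the polarisation of the 1,1-disubstituted alkene and the hydroxyl (which also replaces the allylic C3' hydrogen that an ene transfer on this face would take) are meant to secure them in that order, the last being the untested point.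

Step 5
Reactants: 9 3'-hydroxy spiro adduct
Product: 10 xanthate (O-(3'-yl) S-methyl dithiocarbonate of 9; 2R,4R,1'R,3'S,5'R)
Conditions: NaN(SiMe3)2, THF, −78 °C; CS2; MeI, −78 to 0 °C
Reagents that add atoms: carbon disulfide (S=C=S); iodomethane 2 (CI)
Why: Xanthate formation as the first half of a Barton–McCombie deoxygenation, in which the sodium alkoxide of the secondary C3' carbinol adds to CS2 and the dithiocarbonate is S-methylated, the triketone half having no enolisable hydrogen (C6 and C8 are quaternary) and the low temperature holding back addition of the alkoxide to the vinylogous ester carbon C8a, and since no bond to a stereocentre is broken all five centres are kept.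

Step 6
Reactants: 10 xanthate
Product: 11 target CNP0231252.2 (2R,4R,1'R,5'S)
Conditions: Bu3SnH (5 equiv, about 1 M), AIBN (cat.), PhMe, 100 °C, slow addition of 10
Reagents that add atoms: none
Why: Barton–McCombie radical deoxygenation, in which the stannyl radical adds to the thiocarbonyl sulfur, the C3'–O bond breaks to a secondary radical that is not cyclobutylcarbinyl and so leaves the pinane intact, and at high stannane concentration hydrogen transfer should outrun β-scission of the adjacent C2–O1 bond, C3' becoming a CH2 group so that no stereocentre is made and the four others are untouched.

## Compound list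

1 | 2,4,6-trihydroxyacetophenone (phloroacetophenone) | CC(=O)c1c(O)cc(O)cc1O | starting material
2 | iodomethane | CI | starting material
3 | acetylsyncarpic acid, 2-acetyl-3-hydroxy-4,4,6,6-tetramethylcyclohex-2-ene-1,5-dione | CC(=O)C1=C(O)C(C)(C)C(=O)C(C)(C)C1=O | intermediate
4 | syncarpic acid, 3-hydroxy-4,4,6,6-tetramethylcyclohex-2-ene-1,5-dione | CC1(C)C(O)=CC(=O)C(C)(C)C1=O | intermediate
5 | (1S,5S)-(−)-β-pinene, 6,6-dimethyl-2-methylidenebicyclo[3.1.1]heptane | C=C1CC[C@H]2C[C@@H]1C2(C)C | starting material
6 | (1R,3S,5R)-trans-pinocarveol, 6,6-dimethyl-2-methylidenebicyclo[3.1.1]heptan-3-ol, hydroxyl trans to the gem-dimethyl bridge | C=C1[C@@H](O)C[C@H]2C[C@@H]1C2(C)C | intermediate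
7 | isovaleraldehyde (3-methylbutanal) | CC(C)CC=O | starting material
8 | 2-(3-methylbutylidene)-4,4,6,6-tetramethylcyclohexane-1,3,5-trione (heterodiene, not isolated) | CC(C)CC=C1C(=O)C(C)(C)C(=O)C(C)(C)C1=O | intermediate
9 | (2R,4R,1'R,3'S,5'R)-3'-hydroxy-6,6,8,8,6',6'-hexamethyl-4-(2-methylpropyl)-3,4-dihydrospiro[chromene-2,2'-bicyclo[3.1.1]heptane]-5,7(6H,8H)-dione, hydroxyl cis to O1 | CC(C)C[C@@H]1C[C@@]2([C@@H](O)C[C@H]3C[C@@H]2C3(C)C)OC2=C1C(=O)C(C)(C)C(=O)C2(C)C | intermediate
10 | O-(3'-yl) S-methyl dithiocarbonate (xanthate) of 9, same configuration | CC(C)C[C@@H]1C[C@@]2([C@@H](OC(=S)SC)C[C@H]3C[C@@H]2C3(C)C)OC2=C1C(=O)C(C)(C)C(=O)C2(C)C | intermediate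
11 | (2R,4R,1'R,5'S)-6,6,8,8,6',6'-hexamethyl-4-(2-methylpropyl)-3,4-dihydrospiro[chromene-2,2'-bicyclo[3.1.1]heptane]-5,7(6H,8H)-dione, CNP0231252.2 | CC(C)C[C@@H]1C[C@@]2(CC[C@H]3C[C@@H]2C3(C)C)OC2=C1C(=O)C(C)(C)C(=O)C2(C)C | target

## Step count and risks

Total step count: 6. Longest linear sequence: 5 steps (steps 1, 2, 4, 5 and 6, from 1 to 11); the pinene branch (step 3) joins at step 4.

Steps most likely to fail:

1. Step 4, the one step that goes beyond precedent. The orientational control by the hydroxyl may be weak, so that bonding with the triketone on the C3' flank competes and the C4 configuration is not set cleanly. The free hydroxyl may also capture the heterodiene by oxa-Michael addition, or the heterodiene may be drained by a second molecule of 4 or by tautomerisation to its dienol, faster than the cycloaddition runs. The fallback uses known chemistry: the same one-pot Knoevenagel/oxa-Diels–Alder reaction is run from 4 and 7 on (−)-β-pinene 5 itself, the alkene for which this reaction type is established, again through heterodiene 8. The adduct with oxygen anti to the bridge and the 4R configuration is then the target directly, to be separated by chromatography from its C4 epimer and from ene-type material; steps 3, 5 and 6 fall away. This fallback sets out from 4 and comes back to the route at 11; it makes no new compound, F0.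

2. Step 6. The C3' radical may be lost by β-scission of the neighbouring C2–O1 bond, which opens the dihydropyran ring to a stabilised triketone radical before hydrogen is transferred. The fallback avoids a carbon radical: xanthate 10 is heated in o-dichlorobenzene for a Chugaev syn-elimination, which can only run towards C4' (the one neighbour with a cis hydrogen, C2' being quaternary) and should give the 3',4'-didehydro spiro compound F1. Its strained cis-disubstituted alkene is then reduced with diimide (2-nitrobenzenesulfonyl hydrazide, Et3N), which leaves the tetrasubstituted vinylogous ester alkene and the ketones alone. This fallback sets out from 10 and comes back at 11.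

3. Step 5. The hindered C3' alkoxide may add to the vinylogous ester carbon C8a beside it, moving the enol ether from O1 to the C3' oxygen, instead of adding to CS2. The fallback works without an alkoxide: 9 is acylated under nucleophilic catalysis with phenyl chlorothionoformate (pyridine, DMAP, CH2Cl2) to the O-phenyl thionocarbonate F2, which is reduced with Bu3SnH and AIBN in the same way as a xanthate. This fallback sets out from 9 and comes back at 11.

Further compounds
F0 | step 4 | none | none
F1 | step 6 | 3',4'-didehydro spiro compound (alkene between pinane C3' and C4', otherwise as 11) | CC(C)C[C@@H]1C[C@@]2(C=C[C@H]3C[C@@H]2C3(C)C)OC2=C1C(=O)C(C)(C)C(=O)C2(C)C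
F2 | step 5 | O-phenyl thionocarbonate of 9 (O-(3'-yl) O-phenyl carbonothioate, configuration as 9) | CC(C)C[C@@H]1C[C@@]2([C@@H](OC(=S)Oc4ccccc4)C[C@H]3C[C@@H]2C3(C)C)OC2=C1C(=O)C(C)(C)C(=O)C2(C)C
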